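**Retrosynthetic overview**
1. Ring C is disconnected first: the C2–aryl bond of the (2S)-flavanone goes back to a chromone plus 4-(methoxymethoxy)phenylboronic acid, and the chromone (O1–C2 closure with a one-carbon unit) to a ring A 2-hydroxyacetophenone.
2. Key disconnection: the heptenyl chain on C8 of ring A ends in two identical 4-hydroxyphenyl rings, one on the sp2 carbon C1'' of the E C1''=C2'' alkene and one on the sp3 carbon C7''. Both C–aryl bonds are cut at once, so that C1''≡C2'' (terminal alkyne) and C6''=C7'' (vinyl) belong to one enyne that is coupled twice with the same aryl iodide.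
3. The enyne carries C3'' (rhodium-catalysed conjugate alkynylation of a ring A cinnamaldehyde) and C5'' (asymmetric transfer hydrogenation of an ynone, whose alkyne is then reduced to the vinyl group).
4. Ring order: ring A is bought (5-methoxyresorcinol); the two chain-terminal arenes are attached without ring formation; ring C is closed as the pyranone after the key step; ring B is attached last.

Key step: step 11

Remark (assumption): the absolute sense of the three catalyst-controlled steps (3, 6 and 17) is assigned by analogy with the accepted models of each catalyst family; the ligand antipode named is the one expected to give the drawn configuration, and the mirror-image ligand is to be used if the first assay (Mosher ester or chiral HPLC) shows the opposite sense.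

**Step 1**
Reactants: 1 5-methoxyresorcinol
Product: 2 1-methoxy-3,5-bis(methoxymethoxy)benzene
Conditions: MOMCl (2.5 equiv.), i-Pr2NEt (3 equiv.), CH2Cl2, 0 °C → rt
Reagents that add atoms: chloromethyl methyl ether, COCCl
Why: Williamson-type O-alkylation of both phenols should give the bis-MOM ether, whose acetal oxygens later direct the lithiation between them and which survives every basic and organometallic step.

**Step 2**
Reactants: 2 1-methoxy-3,5-bis(methoxymethoxy)benzene
Product: 5 (2E)-3-[4-methoxy-2,6-bis(methoxymethoxy)phenyl]prop-2-enal, via aryllithium 3 (not isolated), via lithium aminoallyl alkoxide 4 (not isolated)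
Conditions: n-BuLi (1.1 equiv.), THF, 0 °C → rt; Me2NCH=CHCHO (1.3 equiv.), −78 → 0 °C; 1 M HCl, 0 °C
Reagents that add atoms: 3-(dimethylamino)acrolein, CN(C)/C=C/C=O; water, O
Why: Directed ortho-lithiation at the position flanked by both MOM ethers, 1,2-addition of the aryllithium to the vinylogous formamide and acid-induced loss of dimethylamine (vinylogous Bouveault formylation) should give the cinnamaldehyde as the thermodynamically favoured E isomer.

**Step 3**
Reactants: 5 (2E)-3-[4-methoxy-2,6-bis(methoxymethoxy)phenyl]prop-2-enal; 6 ethynyltri(propan-2-yl)silane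
Product: 7 (3R)-3-[4-methoxy-2,6-bis(methoxymethoxy)phenyl]-5-[tri(propan-2-yl)silyl]pent-4-ynal
Conditions: [Rh(OAc)(C2H4)2]2 (2.5 mol %), (R)-DTBM-SEGPHOS (6 mol %), 6 (2 equiv.), MeOH, 40 °C
Reagents that add atoms: none
Why: Rhodium-catalysed asymmetric conjugate alkynylation of an enal, in which the alkynylrhodium species formed by acetate-assisted C–H metalation inserts the enal C=C bond on the face selected by the bulky bisphosphine while the large silyl group suppresses alkyne dimerisation, should set C3'' (R here because the silylalkynyl group outranks the arene).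

**Step 4**
Reactants: 7 (3R)-3-[4-methoxy-2,6-bis(methoxymethoxy)phenyl]-5-[tri(propan-2-yl)silyl]pent-4-ynal
Product: 8 (5R)-5-[4-methoxy-2,6-bis(methoxymethoxy)phenyl]-7-[tri(propan-2-yl)silyl]-1-(trimethylsilyl)hepta-1,6-diyn-3-ol (both C3 epimers)
Conditions: HC≡CSiMe3 (1.5 equiv.), n-BuLi (1.4 equiv.), THF, −78 °C; then 7, −78 → −40 °C; aq. NH4Cl
Reagents that add atoms: ethynyl(trimethyl)silane, C#C[Si](C)(C)C
Why: 1,2-Addition of a lithium acetylide to the aldehyde should give the propargylic alcohol, whose new carbinol centre is formed as an epimer mixture that is erased by the following oxidation.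

**Step 5**
Reactants: 8 (5R)-5-[4-methoxy-2,6-bis(methoxymethoxy)phenyl]-7-[tri(propan-2-yl)silyl]-1-(trimethylsilyl)hepta-1,6-diyn-3-ol
Product: 9 (5R)-5-[4-methoxy-2,6-bis(methoxymethoxy)phenyl]-7-[tri(propan-2-yl)silyl]-1-(trimethylsilyl)hepta-1,6-diyn-3-one
Conditions: Dess–Martin periodinane (1.3 equiv.), CH2Cl2, 0 °C → rt
Reagents that add atoms: none
Why: Dess–Martin oxidation of the secondary propargylic alcohol should give the ynone under near-neutral conditions that leave the MOM ethers, both silylalkynes and the C3'' centre (not α to the carbonyl) untouched.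

**Step 6**
Reactants: 9 (5R)-5-[4-methoxy-2,6-bis(methoxymethoxy)phenyl]-7-[tri(propan-2-yl)silyl]-1-(trimethylsilyl)hepta-1,6-diyn-3-one
Product: 10 (3R,5R)-5-[4-methoxy-2,6-bis(methoxymethoxy)phenyl]-7-[tri(propan-2-yl)silyl]-1-(trimethylsilyl)hepta-1,6-diyn-3-ol
Conditions: Ru[(R,R)-TsNCHPhCHPhNH](p-cymene) (2 mol %), i-PrOH, rt
Reagents that add atoms: none
Why: Asymmetric transfer hydrogenation of an alkynyl ketone by the bifunctional ruthenium amide with isopropanol, in which the alkyne takes the place of the aryl group of an aryl ketone, should set C5'' under catalyst control without added base; the ynone is used instead of the corresponding vinyl ketone because its two carbonyl substituents are differentiated reliably by this catalyst, whereas vinyl and CH2R are too alike for an oxazaborolidine reduction.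

**Step 7**
Reactants: 10 (3R,5R)-5-[4-methoxy-2,6-bis(methoxymethoxy)phenyl]-7-[tri(propan-2-yl)silyl]-1-(trimethylsilyl)hepta-1,6-diyn-3-ol
Product: 11 (3R,5S)-5-[4-methoxy-2,6-bis(methoxymethoxy)phenyl]hepta-1,6-diyn-3-ol
Conditions: n-Bu4NF (2.5 equiv.), THF, 0 °C → rt
Reagents that add atoms: none
Why: Fluoride-induced protodesilylation of both C(sp)–Si bonds should free the two terminal alkynes in one operation; the C5 descriptor changes to S only because the unsilylated alkyne now ranks below the arene.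

**Step 8**
Reactants: 11 (3R,5S)-5-[4-methoxy-2,6-bis(methoxymethoxy)phenyl]hepta-1,6-diyn-3-ol
Product: 12 (3R,5S)-5-[4-methoxy-2,6-bis(methoxymethoxy)phenyl]hept-1-en-6-yn-3-ol
Conditions: NaAlH2(OCH2CH2OMe)2 (3 equiv.), THF, 0 °C → rt; aq. KNaC4H4O6
Reagents that add atoms: none
Why: Hydroxyl-directed trans-hydroalumination of a propargylic alcohol delivers hydride intramolecularly only to the alkyne next to the carbinol, and protonolysis of the alkenylaluminium should give the vinyl group, while the alkyne at C3'' has no alkoxide within reach and is at most deprotonated reversibly.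

**Step 9**
Reactants: 12 (3R,5S)-5-[4-methoxy-2,6-bis(methoxymethoxy)phenyl]hept-1-en-6-yn-3-ol
Product: 13 tert-butyl({(3R,5S)-5-[4-methoxy-2,6-bis(methoxymethoxy)phenyl]hept-1-en-6-yn-3-yl}oxy)dimethylsilane
Conditions: TBSCl (1.5 equiv.), imidazole (3 equiv.), DMF, rt
Reagents that add atoms: tert-butyl(chloro)dimethylsilane, CC(C)(C)[Si](C)(C)Cl
Why: Imidazole-promoted silylation of the secondary allylic alcohol should give the silyl ether, which keeps the hydroxyl from consuming borane in the key step.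

**Step 10**
Reactants: 14 4-iodophenol
Product: 15 1-iodo-4-(methoxymethoxy)benzene
Conditions: MOMCl (1.3 equiv.), i-Pr2NEt (1.5 equiv.), CH2Cl2, 0 °C → rt
Reagents that add atoms: chloromethyl methyl ether, COCCl
Why: Williamson-type O-alkylation of the phenol should give the MOM-protected aryl iodide, which serves as the coupling partner for both chain termini and as the precursor of the ring B boronic acid.

**Step 11**
Reactants: 13 tert-butyl({(3R,5S)-5-[4-methoxy-2,6-bis(methoxymethoxy)phenyl]hept-1-en-6-yn-3-yl}oxy)dimethylsilane; 15 1-iodo-4-(methoxymethoxy)benzene (2.5 equiv.)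
Product: 18 tert-butyl({(3S,5S,6E)-5-[4-methoxy-2,6-bis(methoxymethoxy)phenyl]-1,7-bis[4-(methoxymethoxy)phenyl]hept-6-en-3-yl}oxy)dimethylsilane, via C7''-boryl alkyne 16 (not isolated), via C1''/C7''-bisborane 17 (not isolated)
Conditions: 9-BBN (1.05 equiv.), THF, 0 °C → rt; Cy2BH (1.1 equiv.), THF, 0 °C → rt; then 15 (2.5 equiv.), Pd(dppf)Cl2·CH2Cl2 (10 mol %), AsPh3 (10 mol %), 3 M aq. K3PO4, DMF, rt → 50 °C
Reagents that add atoms: none
Why: 9-BBN adds syn and anti-Markovnikov to the monosubstituted C6''=C7'' alkene, placing boron on C7'', and dicyclohexylborane then adds once to the terminal alkyne to give the (E)-C1''-alkenylborane; after addition of aqueous base both boranes become borates, transmetalate to the arylpalladium iodide formed from 15 and zerovalent palladium, and reductive elimination forms the C7''–aryl (sp3–sp2) and C1''–aryl (sp2–sp2) bonds. The closest known reactions are the B-alkyl Suzuki–Miyaura coupling of alkyl-9-BBN reagents and the coupling of (E)-alkenyldialkylboranes with aryl iodides, here run at the two ends of one molecule with a single aryl iodide because both termini carry the same arene. No ring is closed and no stereocentre is formed: the E geometry of C1''=C2'' follows from the syn hydroboration and is retained through transmetalation, and C3'' and C5'' are spectators, the C5'' descriptor changing from R to S only because the vinyl group becomes a lower-ranking CH2 group. The step needs alkene-before-alkyne selectivity in the first hydroboration, mono-addition at the alkyne, and transfer of the primary alkyl and the alkenyl group in preference to the secondary ligands on boron. The first should be secured by the known preference of 9-BBN for terminal alkenes over terminal alkynes, reinforced by the di-ortho-substituted arene that shields the alkyne at C3'' and by the use of one equivalent; the second by the bulk of dicyclohexylborane; the third by the established transfer order of primary alkyl and alkenyl before secondary alkyl. A crossed first hydroboration would not be fatal, since an (E)-alkenyl-9-BBN species couples to the same product, so only geminal double addition to the alkyne has to be excluded.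

**Step 12**
Reactants: 18 tert-butyl({(3S,5S,6E)-5-[4-methoxy-2,6-bis(methoxymethoxy)phenyl]-1,7-bis[4-(methoxymethoxy)phenyl]hept-6-en-3-yl}oxy)dimethylsilane
Product: 19 tert-butyl({(3S,5S,6E)-5-[3-bromo-4-methoxy-2,6-bis(methoxymethoxy)phenyl]-1,7-bis[4-(methoxymethoxy)phenyl]hept-6-en-3-yl}oxy)dimethylsilane
Conditions: NBS (1.0 equiv.), CH2Cl2–DMF, −60 → −30 °C, dark
Reagents that add atoms: N-bromosuccinimide, O=C1CCC(=O)N1Br
Why: Electrophilic aromatic bromination should occur at one of the two free positions of the trioxygenated ring A, which are the most nucleophilic sites and are equivalent by rotation about the C8–C3'' bond, so that one equivalent at low temperature gives a single monobromide and leaves the mono-oxygenated rings and the styrene alone.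

**Step 13**
Reactants: 19 tert-butyl({(3S,5S,6E)-5-[3-bromo-4-methoxy-2,6-bis(methoxymethoxy)phenyl]-1,7-bis[4-(methoxymethoxy)phenyl]hept-6-en-3-yl}oxy)dimethylsilane
Product: 22 1-{3-[(1E,3S,5S)-5-[(tert-butyldimethylsilyl)oxy]-1,7-bis[4-(methoxymethoxy)phenyl]hept-1-en-3-yl]-6-methoxy-2,4-bis(methoxymethoxy)phenyl}ethan-1-one, via ring A aryllithium 20 (not isolated), via lithium hemiaminal alkoxide 21 (not isolated)
Conditions: n-BuLi (1.1 equiv.), THF, −78 °C; MeC(O)N(OMe)Me (2 equiv.), −78 → 0 °C; aq. NH4Cl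
Reagents that add atoms: N-methoxy-N-methylacetamide, CC(=O)N(C)OC
Why: Bromine–lithium exchange is much faster at −78 °C than deprotonation at C3'' or addition to the styrene, and acylation of the aryllithium with the Weinreb amide should stop at the ketone because the chelated tetrahedral adduct survives until work-up.

**Step 14**
Reactants: 22 1-{3-[(1E,3S,5S)-5-[(tert-butyldimethylsilyl)oxy]-1,7-bis[4-(methoxymethoxy)phenyl]hept-1-en-3-yl]-6-methoxy-2,4-bis(methoxymethoxy)phenyl}ethan-1-one
Product: 23 1-{3-[(1E,3S,5S)-5-[(tert-butyldimethylsilyl)oxy]-1,7-bis[4-(methoxymethoxy)phenyl]hept-1-en-3-yl]-2-hydroxy-6-methoxy-4-(methoxymethoxy)phenyl}ethan-1-one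
Conditions: MgBr2·OEt2 (3 equiv.), Et2O–toluene, 0 °C → rt; H2O
Reagents that add atoms: none
Why: Chelation-assisted acetal cleavage, in which magnesium bridges the ketone oxygen and the neighbouring MOM ether so that bromide opens only that acetal, should free the phenol ortho to the acetyl group while the three MOM ethers without a chelating partner, the methyl ether and the silyl ether remain.

**Step 15**
Reactants: 23 1-{3-[(1E,3S,5S)-5-[(tert-butyldimethylsilyl)oxy]-1,7-bis[4-(methoxymethoxy)phenyl]hept-1-en-3-yl]-2-hydroxy-6-methoxy-4-(methoxymethoxy)phenyl}ethan-1-one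
Product: 25 8-[(1E,3S,5S)-5-[(tert-butyldimethylsilyl)oxy]-1,7-bis[4-(methoxymethoxy)phenyl]hept-1-en-3-yl]-5-methoxy-7-(methoxymethoxy)-4H-chromen-4-one, via enaminone 24 (not isolated)
Conditions: Me2NCH(OMe)2 (3 equiv.), toluene, 90 °C; then AcOH (10 equiv.), toluene, 60 °C
Reagents that add atoms: N,N-dimethylformamide dimethyl acetal, COC(OC)N(C)C
Why: Condensation of the methyl ketone with the formamide acetal gives the enaminone, and acid-promoted conjugate addition of the phenol followed by loss of dimethylamine (addition–elimination, the standard chromone synthesis from a 2-hydroxyacetophenone) should close ring C as the 4-pyranone.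

**Step 16**
Reactants: 15 1-iodo-4-(methoxymethoxy)benzene
Product: 28 [4-(methoxymethoxy)phenyl]boronic acid, via 4-(methoxymethoxy)phenyllithium 26 (not isolated), via lithium aryltriisopropoxyborate 27 (not isolated)
Conditions: B(Oi-Pr)3 (1.5 equiv.), n-BuLi (1.1 equiv.), THF–toluene, −78 °C; 1 M HCl to pH 5, 0 °C
Reagents that add atoms: triisopropyl borate, CC(C)OB(OC(C)C)OC(C)C; water, O
Why: Iodine–lithium exchange with in situ borylation (the aryllithium is trapped by the borate as it forms) and mild hydrolysis of the ate complex should give the arylboronic acid, the MOM ether tolerating the brief cold acidification.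

**Step 17**
Reactants: 25 8-[(1E,3S,5S)-5-[(tert-butyldimethylsilyl)oxy]-1,7-bis[4-(methoxymethoxy)phenyl]hept-1-en-3-yl]-5-methoxy-7-(methoxymethoxy)-4H-chromen-4-one; 28 [4-(methoxymethoxy)phenyl]boronic acid
Product: 29 (2S)-8-[(1E,3S,5S)-5-[(tert-butyldimethylsilyl)oxy]-1,7-bis[4-(methoxymethoxy)phenyl]hept-1-en-3-yl]-5-methoxy-7-(methoxymethoxy)-2-[4-(methoxymethoxy)phenyl]-2,3-dihydro-4H-chromen-4-one
Conditions: [Rh(OH)(cod)]2 (3 mol %), (S)-MeO-F12-BIPHEP (6.6 mol %), 28 (3 equiv.), toluene–H2O (20:1), 30 °C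
Reagents that add atoms: none
Why: Rhodium-catalysed asymmetric 1,4-addition of an arylboronic acid to a chromone (Hayashi–Miyaura type), in which the arylrhodium species inserts the C2=C3 bond on the face selected by the electron-poor atropisomeric bisphosphine and the oxa-π-allyl intermediate is protonated by water, should set C2 as S under catalyst control.

**Step 18**
Reactants: 29 (2S)-8-[(1E,3S,5S)-5-[(tert-butyldimethylsilyl)oxy]-1,7-bis[4-(methoxymethoxy)phenyl]hept-1-en-3-yl]-5-methoxy-7-(methoxymethoxy)-2-[4-(methoxymethoxy)phenyl]-2,3-dihydro-4H-chromen-4-one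
Product: 30 (2S)-7-hydroxy-8-[(1E,3S,5S)-5-hydroxy-1,7-bis(4-hydroxyphenyl)hept-1-en-3-yl]-2-(4-hydroxyphenyl)-5-methoxy-2,3-dihydro-4H-chromen-4-one (CNP0191649.2)
Conditions: HCl (1.25 M in MeOH)–THF (1:1), 0 °C → rt
Reagents that add atoms: none
Why: Acid-catalysed acetal exchange with methanol should remove the four MOM groups and solvolysis the silyl ether, the low temperature being chosen so that neither the flavanone C2 centre (ring opening to the chalcone) nor the 4-hydroxystyrene (protonation and capture by the C5'' hydroxyl) reacts.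

**Compound list**
1 | 5-methoxyresorcinol (5-methoxybenzene-1,3-diol) | COc1cc(O)cc(O)c1 | starting material
2 | 1-methoxy-3,5-bis(methoxymethoxy)benzene | COCOc1cc(OC)cc(OCOC)c1 | intermediate
3 | [4-methoxy-2,6-bis(methoxymethoxy)phenyl]lithium | [Li]c1c(OCOC)cc(OC)cc1OCOC | intermediate
4 | lithium (2E)-3-(dimethylamino)-1-[4-methoxy-2,6-bis(methoxymethoxy)phenyl]prop-2-en-1-olate (racemic) | [Li]OC(/C=C/N(C)C)c1c(OCOC)cc(OC)cc1OCOC | intermediate
5 | (2E)-3-[4-methoxy-2,6-bis(methoxymethoxy)phenyl]prop-2-enal | COCOc1cc(OC)cc(OCOC)c1/C=C/C=O | intermediate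
6 | ethynyltri(propan-2-yl)silane [(triisopropylsilyl)acetylene] | C#C[Si](C(C)C)(C(C)C)C(C)C | starting material
7 | (3R)-3-[4-methoxy-2,6-bis(methoxymethoxy)phenyl]-5-[tri(propan-2-yl)silyl]pent-4-ynal | O=CC[C@@H](C#C[Si](C(C)C)(C(C)C)C(C)C)c1c(OCOC)cc(OC)cc1OCOC | intermediate
8 | (5R)-5-[4-methoxy-2,6-bis(methoxymethoxy)phenyl]-7-[tri(propan-2-yl)silyl]-1-(trimethylsilyl)hepta-1,6-diyn-3-ol (C3 epimers) | C[Si](C)(C)C#CC(O)C[C@@H](C#C[Si](C(C)C)(C(C)C)C(C)C)c1c(OCOC)cc(OC)cc1OCOC | intermediate
9 | (5R)-5-[4-methoxy-2,6-bis(methoxymethoxy)phenyl]-7-[tri(propan-2-yl)silyl]-1-(trimethylsilyl)hepta-1,6-diyn-3-one | C[Si](C)(C)C#CC(=O)C[C@@H](C#C[Si](C(C)C)(C(C)C)C(C)C)c1c(OCOC)cc(OC)cc1OCOC | intermediate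
10 | (3R,5R)-5-[4-methoxy-2,6-bis(methoxymethoxy)phenyl]-7-[tri(propan-2-yl)silyl]-1-(trimethylsilyl)hepta-1,6-diyn-3-ol | C[Si](C)(C)C#C[C@H](O)C[C@@H](C#C[Si](C(C)C)(C(C)C)C(C)C)c1c(OCOC)cc(OC)cc1OCOC | intermediate
11 | (3R,5S)-5-[4-methoxy-2,6-bis(methoxymethoxy)phenyl]hepta-1,6-diyn-3-ol | C#C[C@H](O)C[C@@H](C#C)c1c(OCOC)cc(OC)cc1OCOC | intermediate
12 | (3R,5S)-5-[4-methoxy-2,6-bis(methoxymethoxy)phenyl]hept-1-en-6-yn-3-ol | C=C[C@H](O)C[C@@H](C#C)c1c(OCOC)cc(OC)cc1OCOC | intermediate
13 | tert-butyl({(3R,5S)-5-[4-methoxy-2,6-bis(methoxymethoxy)phenyl]hept-1-en-6-yn-3-yl}oxy)dimethylsilane | COc1cc(OCOC)c([C@H](C#C)C[C@@H](O[Si](C)(C)C(C)(C)C)C=C)c(OCOC)c1 | intermediate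
14 | 4-iodophenol | Oc1ccc(I)cc1 | starting material
15 | 1-iodo-4-(methoxymethoxy)benzene | COCOc1ccc(I)cc1 | intermediate
16 | 9-{(3S,5S)-3-[(tert-butyldimethylsilyl)oxy]-5-[4-methoxy-2,6-bis(methoxymethoxy)phenyl]hept-6-yn-1-yl}-9-borabicyclo[3.3.1]nonane | COc1cc(OCOC)c([C@H](C#C)C[C@@H](O[Si](C)(C)C(C)(C)C)CCB2C3CCCC2CCC3)c(OCOC)c1 | intermediate
17 | 9-{(3S,5S,6E)-3-[(tert-butyldimethylsilyl)oxy]-7-(dicyclohexylboranyl)-5-[4-methoxy-2,6-bis(methoxymethoxy)phenyl]hept-6-en-1-yl}-9-borabicyclo[3.3.1]nonane | COc1cc(OCOC)c([C@H](/C=C/B(C2CCCCC2)C2CCCCC2)C[C@@H](O[Si](C)(C)C(C)(C)C)CCB2C3CCCC2CCC3)c(OCOC)c1 | intermediate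
18 | tert-butyl({(3S,5S,6E)-5-[4-methoxy-2,6-bis(methoxymethoxy)phenyl]-1,7-bis[4-(methoxymethoxy)phenyl]hept-6-en-3-yl}oxy)dimethylsilane | COc1cc(OCOC)c([C@H](/C=C/c2ccc(OCOC)cc2)C[C@@H](O[Si](C)(C)C(C)(C)C)CCc2ccc(OCOC)cc2)c(OCOC)c1 | intermediate
19 | tert-butyl({(3S,5S,6E)-5-[3-bromo-4-methoxy-2,6-bis(methoxymethoxy)phenyl]-1,7-bis[4-(methoxymethoxy)phenyl]hept-6-en-3-yl}oxy)dimethylsilane | COc1cc(OCOC)c([C@H](/C=C/c2ccc(OCOC)cc2)C[C@@H](O[Si](C)(C)C(C)(C)C)CCc2ccc(OCOC)cc2)c(OCOC)c1Br | intermediate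
20 | {3-[(1E,3S,5S)-5-[(tert-butyldimethylsilyl)oxy]-1,7-bis[4-(methoxymethoxy)phenyl]hept-1-en-3-yl]-6-methoxy-2,4-bis(methoxymethoxy)phenyl}lithium | COc1cc(OCOC)c([C@H](/C=C/c2ccc(OCOC)cc2)C[C@@H](O[Si](C)(C)C(C)(C)C)CCc2ccc(OCOC)cc2)c(OCOC)c1[Li] | intermediate
21 | lithium 1-{3-[(1E,3S,5S)-5-[(tert-butyldimethylsilyl)oxy]-1,7-bis[4-(methoxymethoxy)phenyl]hept-1-en-3-yl]-6-methoxy-2,4-bis(methoxymethoxy)phenyl}-1-[methoxy(methyl)amino]ethan-1-olate | COc1cc(OCOC)c([C@H](/C=C/c2ccc(OCOC)cc2)C[C@@H](O[Si](C)(C)C(C)(C)C)CCc2ccc(OCOC)cc2)c(OCOC)c1C(C)(O[Li])N(C)OC | intermediate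
22 | 1-{3-[(1E,3S,5S)-5-[(tert-butyldimethylsilyl)oxy]-1,7-bis[4-(methoxymethoxy)phenyl]hept-1-en-3-yl]-6-methoxy-2,4-bis(methoxymethoxy)phenyl}ethan-1-one | COc1cc(OCOC)c([C@H](/C=C/c2ccc(OCOC)cc2)C[C@@H](O[Si](C)(C)C(C)(C)C)CCc2ccc(OCOC)cc2)c(OCOC)c1C(C)=O | intermediate
23 | 1-{3-[(1E,3S,5S)-5-[(tert-butyldimethylsilyl)oxy]-1,7-bis[4-(methoxymethoxy)phenyl]hept-1-en-3-yl]-2-hydroxy-6-methoxy-4-(methoxymethoxy)phenyl}ethan-1-one | COc1cc(OCOC)c([C@H](/C=C/c2ccc(OCOC)cc2)C[C@@H](O[Si](C)(C)C(C)(C)C)CCc2ccc(OCOC)cc2)c(O)c1C(C)=O | intermediate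
24 | (2E)-1-{3-[(1E,3S,5S)-5-[(tert-butyldimethylsilyl)oxy]-1,7-bis[4-(methoxymethoxy)phenyl]hept-1-en-3-yl]-2-hydroxy-6-methoxy-4-(methoxymethoxy)phenyl}-3-(dimethylamino)prop-2-en-1-one | COc1cc(OCOC)c([C@H](/C=C/c2ccc(OCOC)cc2)C[C@@H](O[Si](C)(C)C(C)(C)C)CCc2ccc(OCOC)cc2)c(O)c1C(=O)/C=C/N(C)C | intermediate
25 | 8-[(1E,3S,5S)-5-[(tert-butyldimethylsilyl)oxy]-1,7-bis[4-(methoxymethoxy)phenyl]hept-1-en-3-yl]-5-methoxy-7-(methoxymethoxy)-4H-chromen-4-one | COc1cc(OCOC)c([C@H](/C=C/c2ccc(OCOC)cc2)C[C@@H](O[Si](C)(C)C(C)(C)C)CCc2ccc(OCOC)cc2)c2occc(=O)c12 | intermediate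
26 | [4-(methoxymethoxy)phenyl]lithium | [Li]c1ccc(OCOC)cc1 | intermediate
27 | lithium [4-(methoxymethoxy)phenyl]tri(propan-2-yloxy)borate | [Li+].CC(C)O[B-](OC(C)C)(OC(C)C)c1ccc(OCOC)cc1 | intermediate
28 | [4-(methoxymethoxy)phenyl]boronic acid | COCOc1ccc(B(O)O)cc1 | intermediate
29 | (2S)-8-[(1E,3S,5S)-5-[(tert-butyldimethylsilyl)oxy]-1,7-bis[4-(methoxymethoxy)phenyl]hept-1-en-3-yl]-5-methoxy-7-(methoxymethoxy)-2-[4-(methoxymethoxy)phenyl]-2,3-dihydro-4H-chromen-4-one | COc1cc(OCOC)c([C@H](/C=C/c2ccc(OCOC)cc2)C[C@@H](O[Si](C)(C)C(C)(C)C)CCc2ccc(OCOC)cc2)c2c1C(=O)C[C@@H](c1ccc(OCOC)cc1)O2 | intermediate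
30 | (2S)-7-hydroxy-8-[(1E,3S,5S)-5-hydroxy-1,7-bis(4-hydroxyphenyl)hept-1-en-3-yl]-2-(4-hydroxyphenyl)-5-methoxy-2,3-dihydro-4H-chromen-4-one | COc1cc(O)c([C@H](/C=C/c2ccc(O)cc2)C[C@@H](O)CCc2ccc(O)cc2)c2c1C(=O)C[C@@H](c1ccc(O)cc1)O2 | target

**Step count and risk**
Total step count: 18. Longest linear sequence: 16 steps (steps 1–9, 11–15, 17, 18); steps 10 and 16 form the side branch from 4-iodophenol.

The three steps most likely to fail:

Step 11. The hydroboration may go to the alkyne first or twice (geminal diboration at C1''), or one of the two boranes may transfer too slowly, so that half-coupled material accumulates and is protodeborylated. Fallback: the two couplings are separated and the alkyne is addressed first with a reagent that does not touch the alkene. Setting out from 13, zirconium-catalysed hydroboration with pinacolborane (HBpin 1.2 equiv., Cp2Zr(H)Cl 10 mol %, Et3N 10 mol %, 40 °C) should give the isolable (E)-alkenyl pinacol boronate F1. Suzuki–Miyaura coupling of F1 with 15 (1.1 equiv., Pd(dppf)Cl2·CH2Cl2, aq. K3PO4, THF, 50 °C) should give the styrene F2 with the vinyl group intact. 9-BBN should then add only to the monosubstituted alkene of F2, the 1,2-disubstituted styrene being far slower, to give the alkylborane F3, which is coupled in the same flask with a second portion of 15 under the palladium conditions of step 11; the sequence comes back to the route at 18.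

Step 3. The electron-rich, doubly ortho-substituted enal may insert too slowly into the alkynyl–rhodium bond, so that alkyne dimerisation takes over, or the facial selectivity may be poor. Fallback: the acceptor is changed to a doubly activated alkylidene malonate equivalent. Setting out from 2, lithiation as in step 2 (aryllithium 3) and quenching with DMF should give, through the lithium hemiaminal alkoxide F4, the benzaldehyde F5. Knoevenagel condensation of F5 with Meldrum's acid (2,2-dimethyl-1,3-dioxane-4,6-dione, pyrrolidinium acetate, benzene, rt → 50 °C) gives the arylidene Meldrum's acid F6. Rhodium/chiral bisphosphine-catalysed conjugate alkynylation of F6 with 6, a known reaction of arylidene Meldrum's acids with silylacetylenes, should give the adduct F7. Methanolysis with decarboxylation (MeOH–pyridine, Cu powder, reflux) gives the methyl ester F8, and i-Bu2AlH (CH2Cl2, −78 °C) reduces F8 through the aluminium hemiacetal F9, which collapses on work-up to the aldehyde; the sequence comes back to the route at 7.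

Step 17. The arylrhodium species may fail to insert the electron-rich chromone that carries the bulky C8 substituent, or the flavanone may open by retro-oxa-Michael reaction and lose its C2 configuration. Fallback: ring C is built by the chalcone route and C2 is secured by separation of diastereomers. Setting out from 23, Claisen–Schmidt condensation with 4-(methoxymethoxy)benzaldehyde (KOH, EtOH, rt) should give the 2'-hydroxychalcone F10. Oxa-Michael cyclisation (NaOAc, EtOH, reflux) should give the flavanone as both C2 epimers, which are diastereomers because C3'' and C5'' are fixed and should be separable by chromatography. The (2S) epimer is 29, where the route is rejoined; the (2R) epimer F11 is returned to the cyclisation conditions, which equilibrate it through F10.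

**Further compounds**
F1 | step 11 | tert-butyl({(3R,5S,6E)-5-[4-methoxy-2,6-bis(methoxymethoxy)phenyl]-7-(4,4,5,5-tetramethyl-1,3,2-dioxaborolan-2-yl)hepta-1,6-dien-3-yl}oxy)dimethylsilane | COc1cc(OCOC)c([C@H](/C=C/B2OC(C)(C)C(C)(C)O2)C[C@@H](O[Si](C)(C)C(C)(C)C)C=C)c(OCOC)c1
F2 | step 11 | tert-butyl({(3R,5S,6E)-5-[4-methoxy-2,6-bis(methoxymethoxy)phenyl]-7-[4-(methoxymethoxy)phenyl]hepta-1,6-dien-3-yl}oxy)dimethylsilane | COc1cc(OCOC)c([C@H](/C=C/c2ccc(OCOC)cc2)C[C@@H](O[Si](C)(C)C(C)(C)C)C=C)c(OCOC)c1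
F3 | step 11 | 9-{(3S,5S,6E)-3-[(tert-butyldimethylsilyl)oxy]-5-[4-methoxy-2,6-bis(methoxymethoxy)phenyl]-7-[4-(methoxymethoxy)phenyl]hept-6-en-1-yl}-9-borabicyclo[3.3.1]nonane | COc1cc(OCOC)c([C@H](/C=C/c2ccc(OCOC)cc2)C[C@@H](O[Si](C)(C)C(C)(C)C)CCB2C3CCCC2CCC3)c(OCOC)c1
F4 | step 3 | lithium (dimethylamino)[4-methoxy-2,6-bis(methoxymethoxy)phenyl]methanolate | [Li]OC(N(C)C)c1c(OCOC)cc(OC)cc1OCOC
F5 | step 3 | 4-methoxy-2,6-bis(methoxymethoxy)benzaldehyde | COCOc1cc(OC)cc(OCOC)c1C=O
F6 | step 3 | 5-{[4-methoxy-2,6-bis(methoxymethoxy)phenyl]methylidene}-2,2-dimethyl-1,3-dioxane-4,6-dione | COCOc1cc(OC)cc(OCOC)c1C=C1C(=O)OC(C)(C)OC1=O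
F7 | step 3 | 5-{(1R)-1-[4-methoxy-2,6-bis(methoxymethoxy)phenyl]-3-[tri(propan-2-yl)silyl]prop-2-yn-1-yl}-2,2-dimethyl-1,3-dioxane-4,6-dione | CC(C)[Si](C#C[C@@H](c1c(OCOC)cc(OC)cc1OCOC)C1C(=O)OC(C)(C)OC1=O)(C(C)C)C(C)C
F8 | step 3 | methyl (3R)-3-[4-methoxy-2,6-bis(methoxymethoxy)phenyl]-5-[tri(propan-2-yl)silyl]pent-4-ynoate | COC(=O)C[C@@H](C#C[Si](C(C)C)(C(C)C)C(C)C)c1c(OCOC)cc(OC)cc1OCOC
F9 | step 3 | diisobutylaluminium hemiacetal of F8, {(3R)-1-methoxy-3-[4-methoxy-2,6-bis(methoxymethoxy)phenyl]-5-[tri(propan-2-yl)silyl]pent-4-yn-1-yl}oxy-bis(2-methylpropyl)alumane | COC(O[Al](CC(C)C)CC(C)C)C[C@@H](C#C[Si](C(C)C)(C(C)C)C(C)C)c1c(OCOC)cc(OC)cc1OCOC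
F10 | step 17 | (2E)-1-{3-[(1E,3S,5S)-5-[(tert-butyldimethylsilyl)oxy]-1,7-bis[4-(methoxymethoxy)phenyl]hept-1-en-3-yl]-2-hydroxy-6-methoxy-4-(methoxymethoxy)phenyl}-3-[4-(methoxymethoxy)phenyl]prop-2-en-1-one | COc1cc(OCOC)c([C@H](/C=C/c2ccc(OCOC)cc2)C[C@@H](O[Si](C)(C)C(C)(C)C)CCc2ccc(OCOC)cc2)c(O)c1C(=O)/C=C/c1ccc(OCOC)cc1
F11 | step 17 | (2R)-8-[(1E,3S,5S)-5-[(tert-butyldimethylsilyl)oxy]-1,7-bis[4-(methoxymethoxy)phenyl]hept-1-en-3-yl]-5-methoxy-7-(methoxymethoxy)-2-[4-(methoxymethoxy)phenyl]-2,3-dihydro-4H-chromen-4-one | COc1cc(OCOC)c([C@H](/C=C/c2ccc(OCOC)cc2)C[C@@H](O[Si](C)(C)C(C)(C)C)CCc2ccc(OCOC)cc2)c2c1C(=O)C[C@H](c1ccc(OCOC)cc1)O2
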